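**Retrosynthetic overview**
1. The ester C–O bond is made last: target ⇐ (3R)-β-cryptoxanthin + palmitoleoyl chloride (the Z-alkene is bought).
2. C7=C8 is made by Horner–Wittig olefination (oxaphosphetane [2+2]/retro-[2+2]) of a C10 allylic phosphine oxide with commercial all-E β-apo-8′-carotenal (C30).
3. Key step: a [2,3]-sigmatropic allyl phosphinite → allyl phosphine oxide rearrangement creates the tetrasubstituted ring C5=C6 bond and the C7–P bond from a tertiary allylic alcohol.
4. That alcohol ⇐ (4R,6R)-actinol by O-silylation, methylenation and SeO2 allylic hydroxylation (ene, then [2,3] shift); C3 is bought and never touched.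
5. Ring order: no carbocycle is constructed. The hydroxylated ring comes from actinol and the β-ring sits in the apocarotenal; the only ring formed is the transient oxaphosphetane.

Assumption: (4R,6R)-actinol, all-E β-apo-8′-carotenal and palmitoleoyl chloride are taken as catalogue compounds; positions C3, C5, C6, C7, C8 are quoted in carotenoid numbering; all polyene work is done under argon in dim light.

**Step 1**
Reactants: 1 (4R,6R)-4-hydroxy-2,2,6-trimethylcyclohexan-1-one (actinol); 2 tert-butyl(chloro)dimethylsilane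
Product: 3 (4R,6R)-4-{[tert-butyl(dimethyl)silyl]oxy}-2,2,6-trimethylcyclohexan-1-one
Conditions: TBSCl (1.2 eq), imidazole (2.5 eq), DMF, rt
Reagents that add atoms: tert-butyl(chloro)dimethylsilane, CC(C)(C)[Si](C)(C)Cl
Why: Imidazole-promoted silylation of the unhindered secondary alcohol forms no stereocenter and leaves the bought carbinol center (future C3) and the ketone untouched.

**Step 2**
Reactants: 3 (4R,6R)-4-{[tert-butyl(dimethyl)silyl]oxy}-2,2,6-trimethylcyclohexan-1-one; 4 methyl(triphenyl)phosphonium bromide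
Product: 5 tert-butyl(dimethyl){[(1R,5R)-3,3,5-trimethyl-4-methylidenecyclohexyl]oxy}silane
Conditions: Ph3PCH3Br (2.5 eq), KOtBu (2.5 eq), toluene, rt → 110 °C
Reagents that add atoms: methyl(triphenyl)phosphonium bromide, C[P+](c1ccccc1)(c1ccccc1)c1ccccc1.[Br-]
Why: Wittig methylenation with salt-free Ph3P=CH2 in hot toluene copes with α,α,α′-trisubstituted cyclohexanones; no stereocenter is formed, and any epimerization at the α-methyl carbon is harmless because step 3 removes that hydrogen.

**Step 3**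
Reactants: 5 tert-butyl(dimethyl){[(1R,5R)-3,3,5-trimethyl-4-methylidenecyclohexyl]oxy}silane; 6 tert-butyl hydroperoxide
Product: 7 (5S)-5-{[tert-butyl(dimethyl)silyl]oxy}-1,3,3-trimethyl-2-methylidenecyclohexan-1-ol
Conditions: SeO2 (0.5 eq), t-BuOOH (70% aq., 3 eq), CH2Cl2, rt
Reagents that add atoms: tert-butyl hydroperoxide, CC(C)(C)OO (its oxygen is relayed by the SeO2 catalyst)
Why: SeO2 allylic hydroxylation takes the only allylic hydrogen (tertiary C5–H) in an ene reaction, and the [2,3]-sigmatropic shift of the allylseleninic acid returns oxygen to C5 with the exocyclic alkene restored; the new carbinol center may form as either epimer without consequence because step 4 makes it sp2.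

**Step 4**
Reactants: 7 (5S)-5-{[tert-butyl(dimethyl)silyl]oxy}-1,3,3-trimethyl-2-methylidenecyclohexan-1-ol; 8 chloro(diphenyl)phosphane
Product: 10 ({(4R)-4-{[tert-butyl(dimethyl)silyl]oxy}-2,6,6-trimethylcyclohex-1-en-1-yl}methyl)(diphenyl)phosphine oxide, via allyl diphenylphosphinite 9 (not isolated)
Conditions: Ph2PCl (1.2 eq), Et3N (1.5 eq), DMAP (0.1 eq), toluene, 0 °C → rt; then 90 °C, Ar
Reagents that add atoms: chloro(diphenyl)phosphane, ClP(c1ccccc1)c1ccccc1
Why: O-phosphinylation gives a P(III) tertiary allyl phosphinite whose suprafacial [2,3]-sigmatropic rearrangement, driven by P=O formation, creates the tetrasubstituted C5=C6 ring bond of the target and the C7–P bond in one event; the transient carbinol center disappears and the silyloxy center is not involved.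

**Step 5**
Reactants: 10 ({(4R)-4-{[tert-butyl(dimethyl)silyl]oxy}-2,6,6-trimethylcyclohex-1-en-1-yl}methyl)(diphenyl)phosphine oxide; 11 all-E 8′-apo-β-caroten-8′-al (β-apo-8′-carotenal)
Product: 13 (3R)-β,β-caroten-3-ol [all-E (3R)-β-cryptoxanthin], via β-cryptoxanthin TBS ether 12 (not isolated)
Conditions: 10 (1.2 eq), KOtBu (1.3 eq), THF, −30 °C → rt, Ar, dark; then TBAF (3 eq), THF, rt
Reagents that add atoms: none
Why: In this Horner–Wittig olefination the phosphinoyl-stabilized allyl anion adds through its CH terminus to the aldehyde and the potassium β-alkoxide collapses through a four-membered oxaphosphetane to the 7E alkene (the 7Z isomer clashes with the ring methyls); fluoride then cleaves only the Si–O bond, so C3 and the bought E-polyene are unchanged.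

**Step 6**
Reactants: 13 (3R)-β,β-caroten-3-ol; 14 (9Z)-hexadec-9-enoyl chloride (palmitoleoyl chloride)
Product: 15 (3R)-β,β-caroten-3-yl (9Z)-hexadec-9-enoate
Conditions: 14 (1.5 eq), pyridine (5 eq), DMAP (0.1 eq), CH2Cl2, 0 °C → rt, Ar, dark
Reagents that add atoms: (9Z)-hexadec-9-enoyl chloride, CCCCCC/C=C\CCCCCCCC(=O)Cl
Why: Pyridine/DMAP-mediated O-acylation (nucleophilic acyl substitution) does not break the C3–O bond, so the R configuration is retained, and the mild conditions leave the Z-alkene and the polyene untouched.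

**Compound list**
1 | (4R,6R)-4-hydroxy-2,2,6-trimethylcyclohexan-1-one (actinol) | O[C@@H]1C[C@@H](C)C(=O)C(C)(C)C1 | starting material
2 | tert-butyl(chloro)dimethylsilane | CC(C)(C)[Si](C)(C)Cl | starting material
3 | (4R,6R)-4-{[tert-butyl(dimethyl)silyl]oxy}-2,2,6-trimethylcyclohexan-1-one | CC(C)(C)[Si](C)(C)O[C@@H]1C[C@@H](C)C(=O)C(C)(C)C1 | intermediate
4 | methyl(triphenyl)phosphonium bromide | C[P+](c1ccccc1)(c1ccccc1)c1ccccc1.[Br-] | starting material
5 | tert-butyl(dimethyl){[(1R,5R)-3,3,5-trimethyl-4-methylidenecyclohexyl]oxy}silane | CC(C)(C)[Si](C)(C)O[C@@H]1C[C@@H](C)C(=C)C(C)(C)C1 | intermediate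
6 | tert-butyl hydroperoxide | CC(C)(C)OO | starting material
7 | (5S)-5-{[tert-butyl(dimethyl)silyl]oxy}-1,3,3-trimethyl-2-methylidenecyclohexan-1-ol (either C1 epimer; that center is erased in step 4, so it is left open) | CC(C)(C)[Si](C)(C)O[C@@H]1CC(C)(O)C(=C)C(C)(C)C1 | intermediate
8 | chloro(diphenyl)phosphane | ClP(c1ccccc1)c1ccccc1 | starting material
9 | (5S)-5-{[tert-butyl(dimethyl)silyl]oxy}-1,3,3-trimethyl-2-methylidenecyclohexyl diphenylphosphinite (C1 open as in 7) | CC(C)(C)[Si](C)(C)O[C@@H]1CC(C)(OP(c2ccccc2)c2ccccc2)C(=C)C(C)(C)C1 | intermediate (not isolated)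
10 | ({(4R)-4-{[tert-butyl(dimethyl)silyl]oxy}-2,6,6-trimethylcyclohex-1-en-1-yl}methyl)(diphenyl)phosphine oxide | CC(C)(C)[Si](C)(C)O[C@@H]1CC(C)=C(CP(=O)(c2ccccc2)c2ccccc2)C(C)(C)C1 | intermediate
11 | all-E 8′-apo-β-caroten-8′-al = (2E,4E,6E,8E,10E,12E,14E,16E)-2,6,11,15-tetramethyl-17-(2,6,6-trimethylcyclohex-1-en-1-yl)heptadeca-2,4,6,8,10,12,14,16-octaenal | O=C/C(C)=C/C=C/C(C)=C/C=C/C=C(C)/C=C/C=C(C)/C=C/C1=C(C)CCCC1(C)C | starting material
12 | tert-butyl(dimethyl){[(3R)-β,β-caroten-3-yl]oxy}silane (all-E; β-cryptoxanthin TBS ether) | CC(C)(C)[Si](C)(C)O[C@@H]1CC(C)=C(/C=C/C(C)=C/C=C/C(C)=C/C=C/C=C(C)/C=C/C=C(C)/C=C/C2=C(C)CCCC2(C)C)C(C)(C)C1 | intermediate (not isolated)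
13 | (3R)-β,β-caroten-3-ol (all-E; (3R)-β-cryptoxanthin) | O[C@@H]1CC(C)=C(/C=C/C(C)=C/C=C/C(C)=C/C=C/C=C(C)/C=C/C=C(C)/C=C/C2=C(C)CCCC2(C)C)C(C)(C)C1 | intermediate
14 | (9Z)-hexadec-9-enoyl chloride (palmitoleoyl chloride) | CCCCCC/C=C\CCCCCCCC(=O)Cl | starting material
15 | (3R)-β,β-caroten-3-yl (9Z)-hexadec-9-enoate (CNP0382087.1) | CCCCCC/C=C\CCCCCCCC(=O)O[C@@H]1CC(C)=C(/C=C/C(C)=C/C=C/C(C)=C/C=C/C=C(C)/C=C/C=C(C)/C=C/C2=C(C)CCCC2(C)C)C(C)(C)C1 | target

**Totals and risks**
Total step count: 6. Longest linear sequence: 6 steps (1 → 15); 11 and 14 are bought, so there is no separate branch.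

The three steps most likely to fail:

Step 3 (SeO2 hydroxylation of a tertiary allylic C–H). It may be sluggish, or the tertiary allylic alcohol may transpose and over-oxidize to the enal. The fallback sets out from 5: radical Wohl–Ziegler bromination (NBS, cat. AIBN, PhCF3, 80 °C) traps the allyl radical at its primary terminus and gives {[(1R)-4-(bromomethyl)-3,5,5-trimethylcyclohex-3-en-1-yl]oxy}(tert-butyl)dimethylsilane F1. Michaelis–Arbuzov reaction of the bromide with ethyl diphenylphosphinite (toluene, 110 °C) then gives phosphine oxide 10, where the route resumes at step 5; steps 3 and 4 are bypassed.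

Step 4 (phosphinylation and [2,3] shift of a hindered tertiary allylic alcohol). The phosphinite may ionize or eliminate to a diene, or be air-oxidized, instead of rearranging. The fallback sets out from 7: Ph3P·HBr in CH2Cl2 at rt captures the allyl cation at its primary terminus (SN1′) and gives ({(4R)-4-{[tert-butyl(dimethyl)silyl]oxy}-2,6,6-trimethylcyclohex-1-en-1-yl}methyl)triphenylphosphonium bromide F2. Its ylide (NaHMDS, THF, −78 °C → rt) undergoes Wittig olefination with 11 and comes back to the route at silyl ether 12, which is desilylated with TBAF as in the second stage of step 5.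

Step 5 (Horner–Wittig coupling of a hindered allyl anion with a C30 polyenal, then desilylation in the same flask). Risks are poor addition, γ-attack, 7Z or other Z isomers, and base-induced polyene degradation. The fallback replaces olefination by sp2–sp2 cross-coupling and sets out from 3 and 11. Ketone 3 has only one α-hydrogen; KHMDS (THF, −78 °C) and PhNTf2 give regiospecifically (4R)-4-{[tert-butyl(dimethyl)silyl]oxy}-2,6,6-trimethylcyclohex-1-en-1-yl trifluoromethanesulfonate F3. Aldehyde 11 is homologated by a boron-Wittig reaction with lithiated bis(pinacolato)borylmethane (LiTMP, THF, −78 °C → rt) to 2-[(1E,3E,5E,7E,9E,11E,13E,15E,17E)-3,7,12,16-tetramethyl-18-(2,6,6-trimethylcyclohex-1-en-1-yl)octadeca-1,3,5,7,9,11,13,15,17-nonaen-1-yl]-4,4,5,5-tetramethyl-1,3,2-dioxaborolane F4. Suzuki–Miyaura coupling of the two (Pd(PPh3)4, aq. K3PO4, THF, rt, dark) forms the C6–C7 bond with retention of alkene geometry and comes back to the route at 12, which is desilylated as in step 5.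

**Further compounds**
F1 | step 3 | {[(1R)-4-(bromomethyl)-3,5,5-trimethylcyclohex-3-en-1-yl]oxy}(tert-butyl)dimethylsilane | CC(C)(C)[Si](C)(C)O[C@@H]1CC(C)=C(CBr)C(C)(C)C1
F2 | step 4 | ({(4R)-4-{[tert-butyl(dimethyl)silyl]oxy}-2,6,6-trimethylcyclohex-1-en-1-yl}methyl)triphenylphosphonium bromide | CC(C)(C)[Si](C)(C)O[C@@H]1CC(C)=C(C[P+](c2ccccc2)(c2ccccc2)c2ccccc2)C(C)(C)C1.[Br-]
F3 | step 5 | (4R)-4-{[tert-butyl(dimethyl)silyl]oxy}-2,6,6-trimethylcyclohex-1-en-1-yl trifluoromethanesulfonate | CC(C)(C)[Si](C)(C)O[C@@H]1CC(C)=C(OS(=O)(=O)C(F)(F)F)C(C)(C)C1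
F4 | step 5 | 2-[(1E,3E,5E,7E,9E,11E,13E,15E,17E)-3,7,12,16-tetramethyl-18-(2,6,6-trimethylcyclohex-1-en-1-yl)octadeca-1,3,5,7,9,11,13,15,17-nonaen-1-yl]-4,4,5,5-tetramethyl-1,3,2-dioxaborolane | CC1(C)OB(/C=C/C(C)=C/C=C/C(C)=C/C=C/C=C(C)/C=C/C=C(C)/C=C/C2=C(C)CCCC2(C)C)OC1(C)C
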